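**Plan**
Retrosynthesis: the C9–Br and C10–Cl bonds go back through a 9,10-epoxide to a C9=C10 alkene, the C11 methylene to a ring-B enone carbonyl, and the cis C3–OH/C4–Br pair to a ring-A enone; the spiro dienedione that results is cut at C4–C5 and C1–C6.
This double cut is possible because ring B (C6–C11) with its C9 methyl, together with C5 and its two methyls, is the carbon skeleton of pulegone: the enone makes C5 an acceptor and, once C5 has reacted, C6 an enolate donor, the polarity needed to graft C4–C3–C2–C1 from a 2-silyloxy-4-methoxydiene.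
Forward: ring B is bought, ring A is annulated onto it, ring B is desaturated, ring A is brominated and reduced, C11 is deoxygenated, and the ring-B alkene is converted into the trans bromochloride.
Stereochemistry: C9 of (R)-pulegone sets the spiro centre C6 and is then erased; C6 steers the C4 bromination and the face of epoxidation; C3 follows C4 (hydride anti to Br); C10 and C9 follow from anti opening of the epoxide and anti capture next to chlorine.
Key step: step 2

Remark: locants follow the spiro[5.5]undecane numbering of the target throughout (ring A C1–C5, spiro C6, ring B C7–C11) rather than lowest-locant rules, and the C11 carbinol centre of 11 and 12 is carried as an epimer mixture because step 7 removes it.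

**Route**

Step 1
Reactants: 1 (E)-4-methoxypent-3-en-2-one; 2 chlorotrimethylsilane
Product: 3 (E)-4-methoxy-2-(trimethylsilyloxy)penta-1,3-diene
Conditions: LDA, THF, −78 °C; then TMSCl, −78 °C → rt; distillation
Reagents that add atoms: chlorotrimethylsilane C[Si](C)(C)Cl
Why: Kinetic deprotonation of the acetyl methyl of the vinylogous ester and O-silylation (silyl enol ether formation) should give the cross-conjugated silyloxydiene with the (E)-enol ether untouched; no stereocentre is formed.

Step 2
Reactants: 3 (E)-4-methoxy-2-(trimethylsilyloxy)penta-1,3-diene; 4 (R)-(+)-pulegone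
Product: 7 (6S,9R)-1,5,5,9-tetramethylspiro[5.5]undec-1-ene-3,11-dione, via titanium enolate 5 (not isolated), via methoxy diketone 6 (not isolated)
Conditions: TiCl4 (1.1 equiv), CH2Cl2, −78 → −30 °C; then 1 M HCl, THF, rt
Reagents that add atoms: none
Why: Proposed new method: TiCl4 bound to the pulegone carbonyl makes C5 electrophilic, and the CH2 terminus of silyloxydiene 3 should add there in a Mukaiyama–Michael step (C4–C5) to give titanium enolate 5, whose side chain is a β-methoxy enone. The enolate carbon C6 then adds to the methoxy-bearing carbon C1 of that vinylogous ester in a 6-(enolexo)-endo-trig Michael closure (C1–C6) to 6, and loss of methanol on acid work-up gives the enone and pulls the congested step forward. The closest known reactions are stepwise Lewis-acid [4+2] annulations of 1-alkoxy-3-silyloxydienes with enones and Mukaiyama–Michael additions to β,β-disubstituted enones; what is new is the joining of two adjacent quaternary carbons on a tetrasubstituted enone. The only new stereocentre, C6, is set by the C9 methyl of pulegone: chair-like axial attack on the enolate half-chair with that methyl equatorial should place C1 cis to it (6S). The step needs 1,4- rather than 1,2-addition and the regiochemistry C4→C5 then C6→C1, both secured by the matched polarity of the diene (nucleophilic CH2, latent electrophilic C–OMe) and of the enone (electrophilic C5, nucleophilic C6 after the first addition); any 6-epimer has to be removed here, because after step 3 it would be the enantiomer.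

Step 3
Reactants: 7 (6S,9R)-1,5,5,9-tetramethylspiro[5.5]undec-1-ene-3,11-dione
Product: 8 (6S)-1,5,5,9-tetramethylspiro[5.5]undeca-1,9-diene-3,11-dione
Conditions: IBX (2 equiv), DMSO/PhMe, 70 °C
Reagents that add atoms: none
Why: IBX-mediated α,β-dehydrogenation of a ketone should act only in ring B, since the C11 ketone can enolise solely toward C10 (C6 is quaternary) whereas the ring-A enone has no hydrogen on C5 and cannot be desaturated further; the C9 stereocentre is erased and C6 is untouched.

Step 4
Reactants: 8 (6S)-1,5,5,9-tetramethylspiro[5.5]undeca-1,9-diene-3,11-dione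
Product: 10 (4R,6R)-4-bromo-1,5,5,9-tetramethylspiro[5.5]undeca-1,9-diene-3,11-dione, via silyl dienol ether 9 (not isolated)
Conditions: LDA, TMSCl, THF, −78 °C; then NBS, THF, −78 °C
Reagents that add atoms: N-bromosuccinimide O=C1CCC(=O)N1Br
Why: Kinetic α′-deprotonation with LDA is possible only in ring A (the ring-B enone has no α′-hydrogen and γ-deprotonation is slower), and electrophilic bromination of the 2-silyloxydiene 9 by NBS at C4 should occur on the face of ring A flanked by the flat C11 carbonyl carbon rather than by the C7 methylene, which sets 4R (Br cis to C11); the α-bromo ketone is used at once so that C4 cannot equilibrate.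

Step 5
Reactants: 10 (4R,6R)-4-bromo-1,5,5,9-tetramethylspiro[5.5]undeca-1,9-diene-3,11-dione
Product: 11 (3S,4R,6R)-4-bromo-1,5,5,9-tetramethylspiro[5.5]undeca-1,9-diene-3,11-diol (C11 epimers)
Conditions: DIBAL-H (3.5 equiv), CH2Cl2, −78 °C; Rochelle salt
Reagents that add atoms: none
Why: DIBAL-H reduces both conjugated ketones in 1,2-fashion; at C3 the hydride should enter anti to the adjacent C–Br bond (polar Felkin–Anh control, the usual course for α-bromo ketones) to give the cis bromohydrin (3S), while the configuration of the new C11 carbinol does not matter because step 7 removes that centre.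

Step 6
Reactants: 11 (3S,4R,6R)-4-bromo-1,5,5,9-tetramethylspiro[5.5]undeca-1,9-diene-3,11-diol (C11 epimers)
Product: 12 (3S,4R,6R)-4-bromo-11-hydroxy-1,5,5,9-tetramethylspiro[5.5]undeca-1,9-dien-3-yl acetate (C11 epimers)
Conditions: Ac2O (1.2 equiv), pyridine, DMAP (cat.), CH2Cl2, 0 °C
Reagents that add atoms: acetic anhydride CC(=O)OC(C)=O
Why: DMAP-catalysed acylation should discriminate on steric grounds, the C3 hydroxyl being an ordinary secondary alcohol and the C11 hydroxyl neopentyl-like next to the spiro carbon; the acetate later suppresses ionisation and hydroxyl-directed epoxidation in ring A.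

Step 7
Reactants: 12 (3S,4R,6R)-4-bromo-11-hydroxy-1,5,5,9-tetramethylspiro[5.5]undeca-1,9-dien-3-yl acetate (C11 epimers)
Product: 13 (3S,4R,6R)-4-bromo-1,5,5,9-tetramethylspiro[5.5]undeca-1,9-dien-3-yl acetate
Conditions: Et3SiH, TFA, CH2Cl2, −40 → −10 °C
Reagents that add atoms: none
Why: Ionic deoxygenation (acid-promoted ionisation of the allylic alcohol, hydride transfer from the silane): the C9–C10–C11 allyl cation should be captured at its secondary terminus C11 to give the more substituted C9=C10 alkene, as in silane reductions of 3-methylcyclohex-2-enols, while the ring-A allylic acetate is an ester with a β-bromine cis to it (no anchimeric help) and should not ionise.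

Step 8
Reactants: 13 (3S,4R,6R)-4-bromo-1,5,5,9-tetramethylspiro[5.5]undeca-1,9-dien-3-yl acetate
Product: 14 (3S,4R,6R,9S,10R)-4-bromo-9,10-epoxy-1,5,5,9-tetramethylspiro[5.5]undec-1-en-3-yl acetate
Conditions: mCPBA (1.1 equiv), NaHCO3, CH2Cl2, −10 → 0 °C
Reagents that add atoms: mCPBA O=C(OO)c1cccc(Cl)c1
Why: Prilezhaev epoxidation should pick the electron-rich trisubstituted ring-B alkene (the ring-A alkene carries an allylic acetate and is flanked by the spiro carbon) and approach anti to C1, the vinylic spiro substituent expected to sit axial on ring B with its methyl above the ring, which places the oxirane oxygen on the C5 face (9S,10R).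

Step 9
Reactants: 14 (3S,4R,6R,9S,10R)-4-bromo-9,10-epoxy-1,5,5,9-tetramethylspiro[5.5]undec-1-en-3-yl acetate
Product: 15 (3S,4R,6R,9S,10S)-4-bromo-10-chloro-9-hydroxy-1,5,5,9-tetramethylspiro[5.5]undec-1-en-3-yl acetate
Conditions: LiCl, AcOH, THF, rt
Reagents that add atoms: lithium chloride [Li+].[Cl-]
Why: Chloride should open the epoxide in SN2 fashion at the less substituted carbon C10 with inversion, which is also the trans-diaxial (Fürst–Plattner) mode, so that chlorine arrives on the C1 face (10S) and the tertiary C9–OH stays on the C5 face; LiCl/AcOH keeps the medium too weakly acidic for SN1 opening at C9.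

Step 10
Reactants: 15 (3S,4R,6R,9S,10S)-4-bromo-10-chloro-9-hydroxy-1,5,5,9-tetramethylspiro[5.5]undec-1-en-3-yl acetate
Product: 16 (3S,4R,6R,9S,10S)-4,9-dibromo-10-chloro-1,5,5,9-tetramethylspiro[5.5]undec-1-en-3-yl acetate
Conditions: TMSBr, CH2Cl2, −20 → 0 °C
Reagents that add atoms: bromotrimethylsilane C[Si](C)(C)Br
Why: SN1-type substitution of the tertiary alcohol: ionisation is assisted by the antiperiplanar (trans-diaxial) C10 chlorine and bromide should be captured axially, anti to that chlorine, so that Br takes the place of OH on the C5 face (9S, Br trans to Cl, methyl equatorial), the arrangement also expected at equilibrium; any elimination product would re-add HBr in the Markovnikov sense, and the cold, short exposure should spare the deactivated allylic acetate.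

Step 11
Reactants: 16 (3S,4R,6R,9S,10S)-4,9-dibromo-10-chloro-1,5,5,9-tetramethylspiro[5.5]undec-1-en-3-yl acetate
Product: 17 (3S,4R,6R,9S,10S)-4,9-dibromo-10-chloro-1,5,5,9-tetramethylspiro[5.5]undec-1-en-3-ol
Conditions: DIBAL-H (2.5 equiv), CH2Cl2, −78 °C; Rochelle salt
Reagents that add atoms: none
Why: Reductive ester cleavage with DIBAL-H at −78 °C should remove the acetate without the basic, protic conditions that could eliminate the tertiary bromide or disturb the bromohydrin; the alkyl halides are inert to DIBAL-H at this temperature and no stereocentre is touched.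

**Compound list**
1 | (E)-4-methoxypent-3-en-2-one | CC(=O)/C=C(\C)OC | starting material
2 | chlorotrimethylsilane | C[Si](C)(C)Cl | starting material
3 | (E)-4-methoxy-2-(trimethylsilyloxy)penta-1,3-diene | C=C(O[Si](C)(C)C)/C=C(\C)OC | intermediate
4 | (R)-(+)-pulegone, (5R)-5-methyl-2-(propan-2-ylidene)cyclohexan-1-one | C[C@@H]1CCC(=C(C)C)C(=O)C1 | starting material
5 | trichlorotitanium enolate of (5R)-2-[(E)-6-methoxy-2-methyl-4-oxohept-5-en-2-yl]-5-methylcyclohexan-1-one (first Michael adduct) | C[C@@H]1CCC(C(C)(C)CC(=O)/C=C(\C)OC)=C(O[Ti](Cl)(Cl)Cl)C1 | intermediate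
6 | (6S,9R)-1-methoxy-1,5,5,9-tetramethylspiro[5.5]undecane-3,11-dione (C1 epimers) | COC1(C)CC(=O)CC(C)(C)[C@@]12CC[C@@H](C)CC2=O | intermediate
7 | (6S,9R)-1,5,5,9-tetramethylspiro[5.5]undec-1-ene-3,11-dione | CC1=CC(=O)CC(C)(C)[C@@]12CC[C@@H](C)CC2=O | intermediate
8 | (6S)-1,5,5,9-tetramethylspiro[5.5]undeca-1,9-diene-3,11-dione | CC1=CC(=O)CC(C)(C)[C@@]12CCC(C)=CC2=O | intermediate
9 | (6R)-1,5,5,9-tetramethyl-3-(trimethylsilyloxy)spiro[5.5]undeca-1,3,9-trien-11-one | CC1=CC(O[Si](C)(C)C)=CC(C)(C)[C@@]12CCC(C)=CC2=O | intermediate
10 | (4R,6R)-4-bromo-1,5,5,9-tetramethylspiro[5.5]undeca-1,9-diene-3,11-dione | CC1=CC(=O)[C@H](Br)C(C)(C)[C@@]12CCC(C)=CC2=O | intermediate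
11 | (3S,4R,6R)-4-bromo-1,5,5,9-tetramethylspiro[5.5]undeca-1,9-diene-3,11-diol (C11 epimers) | CC1=C[C@H](O)[C@H](Br)C(C)(C)[C@@]12CCC(C)=CC2O | intermediate
12 | (3S,4R,6R)-4-bromo-11-hydroxy-1,5,5,9-tetramethylspiro[5.5]undeca-1,9-dien-3-yl acetate (C11 epimers) | CC1=C[C@H](OC(C)=O)[C@H](Br)C(C)(C)[C@@]12CCC(C)=CC2O | intermediate
13 | (3S,4R,6R)-4-bromo-1,5,5,9-tetramethylspiro[5.5]undeca-1,9-dien-3-yl acetate | CC1=C[C@H](OC(C)=O)[C@H](Br)C(C)(C)[C@@]12CCC(C)=CC2 | intermediate
14 | (3S,4R,6R,9S,10R)-4-bromo-9,10-epoxy-1,5,5,9-tetramethylspiro[5.5]undec-1-en-3-yl acetate | CC1=C[C@H](OC(C)=O)[C@H](Br)C(C)(C)[C@@]12CC[C@]3(C)O[C@@H]3C2 | intermediate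
15 | (3S,4R,6R,9S,10S)-4-bromo-10-chloro-9-hydroxy-1,5,5,9-tetramethylspiro[5.5]undec-1-en-3-yl acetate | CC1=C[C@H](OC(C)=O)[C@H](Br)C(C)(C)[C@@]12CC[C@](C)(O)[C@@H](Cl)C2 | intermediate
16 | (3S,4R,6R,9S,10S)-4,9-dibromo-10-chloro-1,5,5,9-tetramethylspiro[5.5]undec-1-en-3-yl acetate | CC1=C[C@H](OC(C)=O)[C@H](Br)C(C)(C)[C@@]12CC[C@](C)(Br)[C@@H](Cl)C2 | intermediate
17 | (3S,4R,6R,9S,10S)-4,9-dibromo-10-chloro-1,5,5,9-tetramethylspiro[5.5]undec-1-en-3-ol | CC1=C[C@H](O)[C@H](Br)C(C)(C)[C@@]12CC[C@](C)(Br)[C@@H](Cl)C2 | target

**Totals**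
Total steps: 11. Longest linear sequence: 11 steps (1 → 17); 10 steps from pulegone 4.

**Steps most likely to fail**

Step 2 (Proposed new method). The conjugate addition may not take place at the tetrasubstituted enone, the diene being consumed by the Lewis acid instead. The sequence may also stop at enolate 5, because closing C1–C6 between two quaternary carbons is too slow. Poor facial selectivity at C6 is the lesser worry. The fallback uses known reactions and runs from 4 back to 7. Hosomi–Sakurai conjugate allylation of pulegone (allyltrimethylsilane, TiCl4) forms the C4–C5 bond and gives (5R)-5-methyl-2-(2-methylpent-4-en-2-yl)cyclohexan-1-one F1. Ozonolysis with reductive work-up gives 3-methyl-3-[(4R)-4-methyl-2-oxocyclohexyl]butanal F2. 1-Propynylmagnesium bromide should add to the aldehyde in preference to the hindered ketone and give (5R)-2-(4-hydroxy-2-methylhept-5-yn-2-yl)-5-methylcyclohexan-1-one F3. Dess–Martin oxidation gives the ynone (5R)-5-methyl-2-(2-methyl-4-oxohept-5-yn-2-yl)cyclohexan-1-one F4. A base (Cs2CO3 or catalytic t-BuOK) should then bring about the intramolecular 6-endo-dig Michael addition of the C6 enolate to the ynone, which forms C1–C6 and gives 7 directly, with C6 set by the same axial-attack argument.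

Step 7. Hydride may be delivered to the tertiary allyl terminus C9, giving the C10=C11 isomer. A ring-A bond may migrate from the spiro carbon to the cationic C11, or the ring-A acetate may ionise. The fallback runs from 12 back to 13 and replaces the free cation by a π-allylpalladium complex. The C11 hydroxyl is converted with methyl chloroformate, pyridine and DMAP into (3S,4R,6R)-3-acetoxy-4-bromo-1,5,5,9-tetramethylspiro[5.5]undeca-1,9-dien-11-yl methyl carbonate F5. Pd(PPh3)4 with NaBH4 in THF should then effect hydrogenolysis: allyl carbonates ionise with Pd(0) where allyl acetates are left, and borohydride attacks the less substituted allyl terminus, which again gives 13.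

Step 9. Opening may occur at the tertiary carbon C9 if the transition state gains SN1 character, or it may be very slow because chloride has to enter C10 syn-axial to C1. The fallback runs from 13 back to 15 and puts the leaving group on C10 alone. OsO4/NMO dihydroxylation of the ring-B alkene on the same (C5) face gives (3S,4R,6R,9S,10R)-4-bromo-9,10-dihydroxy-1,5,5,9-tetramethylspiro[5.5]undec-1-en-3-yl acetate F6. Mesylation of the secondary hydroxyl (MsCl, Et3N) gives (3S,4R,6R,9S,10R)-4-bromo-9-hydroxy-10-(methanesulfonyloxy)-1,5,5,9-tetramethylspiro[5.5]undec-1-en-3-yl acetate F7. LiCl in DMF should displace the mesylate with inversion to give 15; the cis tertiary hydroxyl cannot close an epoxide.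

**Further compounds**
F1 | step 2 | (5R)-5-methyl-2-(2-methylpent-4-en-2-yl)cyclohexan-1-one (C2 epimers) | C=CCC(C)(C)C1CC[C@@H](C)CC1=O
F2 | step 2 | 3-methyl-3-[(4R)-4-methyl-2-oxocyclohexyl]butanal | O=CCC(C)(C)C1CC[C@@H](C)CC1=O
F3 | step 2 | (5R)-2-(4-hydroxy-2-methylhept-5-yn-2-yl)-5-methylcyclohexan-1-one (carbinol epimers) | CC#CC(O)CC(C)(C)C1CC[C@@H](C)CC1=O
F4 | step 2 | (5R)-5-methyl-2-(2-methyl-4-oxohept-5-yn-2-yl)cyclohexan-1-one | CC#CC(=O)CC(C)(C)C1CC[C@@H](C)CC1=O
F5 | step 7 | (3S,4R,6R)-3-acetoxy-4-bromo-1,5,5,9-tetramethylspiro[5.5]undeca-1,9-dien-11-yl methyl carbonate (C11 epimers) | CC1=C[C@H](OC(C)=O)[C@H](Br)C(C)(C)[C@@]12CCC(C)=CC2OC(=O)OC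
F6 | step 9 | (3S,4R,6R,9S,10R)-4-bromo-9,10-dihydroxy-1,5,5,9-tetramethylspiro[5.5]undec-1-en-3-yl acetate | CC1=C[C@H](OC(C)=O)[C@H](Br)C(C)(C)[C@@]12CC[C@](C)(O)[C@H](O)C2
F7 | step 9 | (3S,4R,6R,9S,10R)-4-bromo-9-hydroxy-10-(methanesulfonyloxy)-1,5,5,9-tetramethylspiro[5.5]undec-1-en-3-yl acetate | CC1=C[C@H](OC(C)=O)[C@H](Br)C(C)(C)[C@@]12CC[C@](C)(O)[C@H](OS(C)(=O)=O)C2
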